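The furanone ring (O1, C2, C3, C3a, C7a) is read as the closed form of an o-hydroxyaryl 1,2-diketone: hemiketal C2 sits between phenolic O1 and aryl ketone C3. It is therefore made by contracting the six-membered pyranone ring of a 3-alkyl-4-hydroxy-5-methylcoumarin. Its C3 hydroperoxide, a 3-hydroperoxychromane-2,4-dione that already carries the whole oxidised farnesyl chain, collapses through a dioxetanone, extrudes the lactone carbonyl as CO2 and recloses on O1 in one operation under a chiral bifunctional amine. The coumarin comes from Tsuji–Trost C3-allylation with a dienone allylic acetate built from geranyl acetate by allylic oxidation and a Nozaki–Hiyama–Kishi coupling.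

Key step: step 9

Remark (assumption): the C2 hemiketal can racemise through its open hydroxyaryl diketone form. It is assumed to hold its configuration under neutral, aprotic, cold handling, so it is formed in the last step and is not exposed to acid, base or protic media afterwards.

Step 1
Reactants: 1 geranyl acetate
Product: 2 (2E,6E)-8-hydroxy-3,7-dimethylocta-2,6-dien-1-yl acetate
Conditions: SeO2 (0.1 equiv), t-BuOOH (2 equiv), salicylic acid (cat.), CH2Cl2, 23 °C
Reagents that add atoms: tert-butyl hydroperoxide, CC(C)(C)OO (terminal oxidant; its oxygen is passed on by catalytic selenium dioxide, O=[Se]=O)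
Why: Catalytic SeO2 allylic oxidation (ene reaction, then [2,3]-sigmatropic shift) should attack the (E)-methyl group of the electron-richer 6,7-alkene, the 2,3-alkene being deactivated by the allylic acetate, and give the E-allylic alcohol.

Step 2
Reactants: 2 (2E,6E)-8-hydroxy-3,7-dimethylocta-2,6-dien-1-yl acetate
Product: 3 (2E,6E)-3,7-dimethyl-8-oxoocta-2,6-dien-1-yl acetate
Conditions: activated MnO2 (15 equiv), CH2Cl2, 23 °C
Reagents that add atoms: none
Why: Allylic alcohol oxidation with MnO2 should stop at the enal and leave the acetate and both alkene geometries untouched; any 3 already formed in step 1 is carried along.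

Step 3
Reactants: 4 2-methylbut-3-yn-2-ol
Product: 6 (E)-4-iodo-2-methylbut-3-en-2-ol, via vinylstannane 5 (not isolated)
Conditions: Bu3SnH, PdCl2(PPh3)2 (2 mol %), THF, 0 to 23 °C; then I2, CH2Cl2, 0 °C
Reagents that add atoms: iodine, II; tributyltin hydride, CCCC[SnH](CCCC)CCCC (its tin is present only in 5)
Why: Pd-catalysed syn-hydrostannation should place tin at the unhindered alkyne terminus (E), and iododestannylation proceeds with retention of the alkene geometry.

Step 4
Reactants: 3 (2E,6E)-3,7-dimethyl-8-oxoocta-2,6-dien-1-yl acetate; 6 (E)-4-iodo-2-methylbut-3-en-2-ol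
Product: 7 (2E,6E,9E)-8,11-dihydroxy-3,7,11-trimethyldodeca-2,6,9-trien-1-yl acetate (racemic at C8)
Conditions: CrCl2 (4 equiv), NiCl2 (2 mol %), DMF, 23 °C
Reagents that add atoms: none
Why: In the Nozaki–Hiyama–Kishi coupling the vinylchromium species, formed with retention of the E geometry, should add 1,2 to the enal and tolerate the acetate and the free tertiary alcohol; the new carbinol centre is formed without control and is removed in step 5.

Step 5
Reactants: 7 (2E,6E,9E)-8,11-dihydroxy-3,7,11-trimethyldodeca-2,6,9-trien-1-yl acetate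
Product: 8 (2E,6E,9E)-11-hydroxy-3,7,11-trimethyl-8-oxododeca-2,6,9-trien-1-yl acetate
Conditions: activated MnO2 (20 equiv), CH2Cl2, 23 °C
Reagents that add atoms: none
Why: MnO2 should oxidise the doubly allylic secondary alcohol to the cross-conjugated dienone, while the tertiary alcohol cannot be oxidised and the acetate is inert.

Step 6
Reactants: 9 1-(2-hydroxy-6-methylphenyl)ethan-1-one
Product: 10 4-hydroxy-5-methyl-2H-chromen-2-one
Conditions: NaH (4 equiv), (EtO)2CO, toluene, 110 °C; then aq HCl
Reagents that add atoms: diethyl carbonate, CCOC(=O)OCC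
Why: Claisen-type C-acylation of the ketone enolate by the carbonate followed by lactonisation onto the phenoxide is the standard construction of 4-hydroxycoumarins.

Step 7
Reactants: 8 (2E,6E,9E)-11-hydroxy-3,7,11-trimethyl-8-oxododeca-2,6,9-trien-1-yl acetate; 10 4-hydroxy-5-methyl-2H-chromen-2-one (2 equiv)
Product: 11 4-hydroxy-3-[(2E,6E,9E)-11-hydroxy-3,7,11-trimethyl-8-oxododeca-2,6,9-trien-1-yl]-5-methyl-2H-chromen-2-one
Conditions: Pd(PPh3)4 (5 mol %), Et3N, THF, 50 °C; pH 4 buffer work-up
Reagents that add atoms: none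
Why: In this Tsuji–Trost allylation the soft 4-oxidocoumarin should attack the unsubstituted terminus of the π-allylpalladium complex and give the linear C3-allyl product with the 2E geometry kept; any O-allyl ether re-ionises under Pd(0) and funnels to the C-alkylated product, and excess 10 limits double allylation.

Step 8
Reactants: 11 4-hydroxy-3-[(2E,6E,9E)-11-hydroxy-3,7,11-trimethyl-8-oxododeca-2,6,9-trien-1-yl]-5-methyl-2H-chromen-2-one
Product: 12 3-hydroperoxy-3-[(2E,6E,9E)-11-hydroxy-3,7,11-trimethyl-8-oxododeca-2,6,9-trien-1-yl]-5-methylchromane-2,4-dione (racemic at C3)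
Conditions: Mn(OAc)3·2H2O (5 mol %), O2 (1 atm), AcOH, 23 °C, dark; cold extractive work-up, no chromatography
Reagents that add atoms: dioxygen, O=O
Why: Mn(III)-catalysed aerobic α-hydroperoxidation of 2-substituted cyclic 1,3-dicarbonyl compounds: the Mn(III) enolate gives the C3 radical, which traps O2 and is reduced and protonated to the tertiary hydroperoxide, and the acidic medium keeps the hydroperoxide from collapsing; the C3 centre is destroyed in step 9, so the racemate is used.

Step 9
Reactants: 12 3-hydroperoxy-3-[(2E,6E,9E)-11-hydroxy-3,7,11-trimethyl-8-oxododeca-2,6,9-trien-1-yl]-5-methylchromane-2,4-dione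
Product: 15 (2R)-2-hydroxy-2-[(2E,6E,9E)-11-hydroxy-3,7,11-trimethyl-8-oxododeca-2,6,9-trien-1-yl]-4-methyl-1-benzofuran-3(2H)-one, via dioxetanone 13 (not isolated), via diketone 14 (not isolated)
Conditions: quinidine- or quinine-derived 3,5-bis(trifluoromethyl)phenyl squaramide (10 mol %, pseudoenantiomer giving the (2R) product), toluene (0.01 M), −40 °C, argon; cold filtration through neutral silica
Reagents that add atoms: none
Why: Proposed new method: the quinuclidine nitrogen deprotonates the hydroperoxide, the peroxy anion adds to the adjacent aryl-lactone carbonyl and expels the phenoxide (α-peroxylactone 13), 13 loses CO2 to give the o-hydroxyaryl 1,2-diketone 14, and the phenol oxygen adds to the alkyl-side ketone, so that the six-membered pyranone ring of 12 ends as the five-membered furanone ring with the former coumarin C3 as hemiketal carbon C2. The closest known reaction types are the base-triggered dioxetanone collapse of α-hydroperoxy aryl esters with loss of CO2, the oxidative decarboxylative contraction of 3-substituted 4-hydroxycoumarins to 2-hydroxybenzofuran-3(2H)-ones, and squaramide-controlled additions to 1,2-dicarbonyl compounds. The dioxetanone closes 4-exo-trig and the furanone 5-exo-trig. C2 is the only new stereocentre and is meant to be set in the 5-exo-trig closure by the catalyst: the squaramide N–H pair binds the vicinal diketone and the ammonium–phenoxide ion pair delivers O1 to one face, the catalyst pseudoenantiomer needed for (2R) being assigned by a test reaction; both C3 epimers of 12 converge on achiral 14. The step needs peroxide attack at the lactone carbonyl and not at the C4 ketone, which the phenoxide leaving group and the peri 5-methyl group next to C4 should secure, and it needs the catalysed closure to outrun the uncatalysed one and the reopening of the hemiketal, hence the low temperature, the dilute non-polar solvent and the neutral cold work-up.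

Compound list

1 | geranyl acetate | CC(=O)OC/C=C(\C)CCC=C(C)C | starting material
2 | (2E,6E)-8-hydroxy-3,7-dimethylocta-2,6-dien-1-yl acetate | CC(=O)OC/C=C(\C)CC/C=C(\C)CO | intermediate
3 | (2E,6E)-3,7-dimethyl-8-oxoocta-2,6-dien-1-yl acetate | CC(=O)OC/C=C(\C)CC/C=C(\C)C=O | intermediate
4 | 2-methylbut-3-yn-2-ol | CC(C)(O)C#C | starting material
5 | (E)-2-methyl-4-(tributylstannyl)but-3-en-2-ol | CCCC[Sn](CCCC)(CCCC)/C=C/C(C)(C)O | intermediate (not isolated)
6 | (E)-4-iodo-2-methylbut-3-en-2-ol | CC(C)(O)/C=C/I | intermediate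
7 | (2E,6E,9E)-8,11-dihydroxy-3,7,11-trimethyldodeca-2,6,9-trien-1-yl acetate, racemic at C8 | CC(=O)OC/C=C(\C)CC/C=C(\C)C(O)/C=C/C(C)(C)O | intermediate
8 | (2E,6E,9E)-11-hydroxy-3,7,11-trimethyl-8-oxododeca-2,6,9-trien-1-yl acetate | CC(=O)OC/C=C(\C)CC/C=C(\C)C(=O)/C=C/C(C)(C)O | intermediate
9 | 1-(2-hydroxy-6-methylphenyl)ethan-1-one | CC(=O)c1c(C)cccc1O | starting material
10 | 4-hydroxy-5-methyl-2H-chromen-2-one | Cc1cccc2OC(=O)C=C(O)c12 | intermediate
11 | 4-hydroxy-3-[(2E,6E,9E)-11-hydroxy-3,7,11-trimethyl-8-oxododeca-2,6,9-trien-1-yl]-5-methyl-2H-chromen-2-one | Cc1cccc2OC(=O)C(C/C=C(\C)CC/C=C(\C)C(=O)/C=C/C(C)(C)O)=C(O)c12 | intermediate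
12 | 3-hydroperoxy-3-[(2E,6E,9E)-11-hydroxy-3,7,11-trimethyl-8-oxododeca-2,6,9-trien-1-yl]-5-methylchromane-2,4-dione, racemic at C3 | Cc1cccc2OC(=O)C(OO)(C/C=C(\C)CC/C=C(\C)C(=O)/C=C/C(C)(C)O)C(=O)c12 | intermediate
13 | 4-(2-hydroxy-6-methylbenzoyl)-4-[(2E,6E,9E)-11-hydroxy-3,7,11-trimethyl-8-oxododeca-2,6,9-trien-1-yl]-1,2-dioxetan-3-one | Cc1cccc(O)c1C(=O)C1(C/C=C(\C)CC/C=C(\C)C(=O)/C=C/C(C)(C)O)OOC1=O | intermediate (not isolated)
14 | (4E,8E,11E)-13-hydroxy-1-(2-hydroxy-6-methylphenyl)-5,9,13-trimethyltetradeca-4,8,11-triene-1,2,10-trione | Cc1cccc(O)c1C(=O)C(=O)C/C=C(\C)CC/C=C(\C)C(=O)/C=C/C(C)(C)O | intermediate (not isolated)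
15 | (2R)-2-hydroxy-2-[(2E,6E,9E)-11-hydroxy-3,7,11-trimethyl-8-oxododeca-2,6,9-trien-1-yl]-4-methyl-1-benzofuran-3(2H)-one | C/C(=C\C[C@@]1(O)Oc2cccc(C)c2C1=O)CC/C=C(\C)C(=O)/C=C/C(C)(C)O | target

Total step count: 9
Longest linear sequence: 7 steps (steps 1, 2, 4, 5, 7, 8, 9, from geranyl acetate)

Steps most likely to fail

Step 9 (Proposed new method). The uncatalysed ring closure and catalyst-mediated reopening of the hemiketal may erode the facial selectivity, and the peroxy anion may add to the C4 ketone and cleave the C3–C4 bond instead of the lactone. The fallback uses known reactions only; it sets out from 12 and comes back at 15. The hydroperoxide is reduced with Ph3P (CH2Cl2, 0 °C) to 3-hydroxy-3-[(2E,6E,9E)-11-hydroxy-3,7,11-trimethyl-8-oxododeca-2,6,9-trien-1-yl]-5-methylchromane-2,4-dione F1. LiOH in aqueous THF opens the lactone, and on acidification the β-keto acid decarboxylates to the acyloin (4E,8E,11E)-2,13-dihydroxy-1-(2-hydroxy-6-methylphenyl)-5,9,13-trimethyltetradeca-4,8,11-triene-1,10-dione F2. Dess–Martin oxidation gives diketone 14, which should close on its own to racemic 2-hydroxy-2-[(2E,6E,9E)-11-hydroxy-3,7,11-trimethyl-8-oxododeca-2,6,9-trien-1-yl]-4-methyl-1-benzofuran-3(2H)-one F3. Preparative SFC on a chiral stationary phase then separates 15 from its (2S)-enantiomer F4, which can be racemised with a trace of Et3N and resubmitted.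

Step 8. The intermediate C3 peroxyl radical may cyclise 5-exo onto the neighbouring trisubstituted alkene (1,2-dioxolane formation) or start radical-chain autoxidation of the polyene. The fallback replaces the radical pathway by an ionic oxygenation; it sets out from 11 and comes back at 12. The fluoride-activated enol of 11 (Bu4NF) is photooxygenated with singlet oxygen (O2, tetraphenylporphyrin, visible light, CH2Cl2, −78 °C), stopped after one equivalent of O2 and quenched with AcOH; no new compound is made (F0).

Step 7. Conjugate addition of the coumarin enolate to the cross-conjugated dienone and double allylation at C3 may compete with the wanted mono-allylation. The fallback allylates before the dienone exists; it sets out from 2 and 10 and comes back at 11. Pd(PPh3)4/Et3N allylation of 10 with 2 should give 4-hydroxy-3-[(2E,6E)-8-hydroxy-3,7-dimethylocta-2,6-dien-1-yl]-5-methyl-2H-chromen-2-one F5. Dess–Martin oxidation gives 4-hydroxy-3-[(2E,6E)-3,7-dimethyl-8-oxoocta-2,6-dien-1-yl]-5-methyl-2H-chromen-2-one F6. Nozaki–Hiyama–Kishi coupling of its sodium salt with 6 gives 4-hydroxy-3-[(2E,6E,9E)-8,11-dihydroxy-3,7,11-trimethyldodeca-2,6,9-trien-1-yl]-5-methyl-2H-chromen-2-one F7, and Dess–Martin oxidation of the secondary alcohol gives 11.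

Further compounds

F1 | step 9 | 3-hydroxy-3-[(2E,6E,9E)-11-hydroxy-3,7,11-trimethyl-8-oxododeca-2,6,9-trien-1-yl]-5-methylchromane-2,4-dione | Cc1cccc2OC(=O)C(O)(C/C=C(\C)CC/C=C(\C)C(=O)/C=C/C(C)(C)O)C(=O)c12
F2 | step 9 | (4E,8E,11E)-2,13-dihydroxy-1-(2-hydroxy-6-methylphenyl)-5,9,13-trimethyltetradeca-4,8,11-triene-1,10-dione | Cc1cccc(O)c1C(=O)C(O)C/C=C(\C)CC/C=C(\C)C(=O)/C=C/C(C)(C)O
F3 | step 9 | racemic 2-hydroxy-2-[(2E,6E,9E)-11-hydroxy-3,7,11-trimethyl-8-oxododeca-2,6,9-trien-1-yl]-4-methyl-1-benzofuran-3(2H)-one | C/C(=C\CC1(O)Oc2cccc(C)c2C1=O)CC/C=C(\C)C(=O)/C=C/C(C)(C)O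
F4 | step 9 | (2S)-2-hydroxy-2-[(2E,6E,9E)-11-hydroxy-3,7,11-trimethyl-8-oxododeca-2,6,9-trien-1-yl]-4-methyl-1-benzofuran-3(2H)-one | C/C(=C\C[C@]1(O)Oc2cccc(C)c2C1=O)CC/C=C(\C)C(=O)/C=C/C(C)(C)O
F0 | step 8 | none | none
F5 | step 7 | 4-hydroxy-3-[(2E,6E)-8-hydroxy-3,7-dimethylocta-2,6-dien-1-yl]-5-methyl-2H-chromen-2-one | Cc1cccc2OC(=O)C(C/C=C(\C)CC/C=C(\C)CO)=C(O)c12
F6 | step 7 | 4-hydroxy-3-[(2E,6E)-3,7-dimethyl-8-oxoocta-2,6-dien-1-yl]-5-methyl-2H-chromen-2-one | Cc1cccc2OC(=O)C(C/C=C(\C)CC/C=C(\C)C=O)=C(O)c12
F7 | step 7 | 4-hydroxy-3-[(2E,6E,9E)-8,11-dihydroxy-3,7,11-trimethyldodeca-2,6,9-trien-1-yl]-5-methyl-2H-chromen-2-one | Cc1cccc2OC(=O)C(C/C=C(\C)CC/C=C(\C)C(O)/C=C/C(C)(C)O)=C(O)c12
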